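**Retrosynthetic overview**
1. The target is traced back to its tribenzyl ether; the last step is hydrogenolysis of the 5-, 7- and 8'-O-benzyl groups.
2. Ring C of the tribenzyl ether is cut at the aryl ketone bond C4–C4a and at O1–C2, giving a 4-aryl-β-lactone and 3,5-bis(benzyloxy)phenol. In the forward sense the aryloxide inverts the lactone carbon (O1–C2), and the carboxyl carbon C4 set free then acylates C4a and closes ring C.
3. Enabling feature: ring A is a 1,3,5-trioxygenated benzene. In the 3,5-bis(benzyloxy)phenyl ether the two CH carbons ortho to O1 (future C4a and C8) are equivalent, and each is ortho, ortho and para to three oxygens. C2 is benzylic and 1,3 to C4, which is exactly the carbinol carbon of a β-lactone.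
4. The β-lactone comes from 8-(benzyloxy)-2,2-dimethyl-4-oxochroman-6-carbaldehyde and ketene by catalytic asymmetric [2+2]. The aldehyde comes from 2'-hydroxy-3'-methoxyacetophenone by para-bromination, Kabbe condensation, O-demethylation, benzylation and Pd formylation.
5. Order of ring formation: ring D (dimethylpyranone fused to ring B, step 2), then the temporary oxetanone (step 6), then ring C (step 7). Rings A and B are bought as arenes.

Key step: step 7

Assumption: the quinine-derived catalyst of step 6 adds to the Re face of the aldehyde and gives the 4R lactone, by analogy with Nelson's alkaloid-catalysed ketene–aldehyde cycloaddition; if the sense is opposite on this aldehyde, the quinidine-derived pseudoenantiomer is used.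

**Step 1**
Reactants: 1 1-(2-hydroxy-3-methoxyphenyl)ethan-1-one
Product: 2 1-(5-bromo-2-hydroxy-3-methoxyphenyl)ethan-1-one
Conditions: NBS, MeCN, 0 °C to rt
Reagents that add atoms: N-bromosuccinimide, O=C1CCC(=O)N1Br
Why: Electrophilic aromatic bromination should go para to the free phenol, the only ortho/para position of the hydroxyl group that is open.

**Step 2**
Reactants: 2 1-(5-bromo-2-hydroxy-3-methoxyphenyl)ethan-1-one
Product: 4 6-bromo-8-methoxy-2,2-dimethylchroman-4-one, via enone 3 (not isolated)
Conditions: acetone, pyrrolidine, MeOH, 60 °C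
Reagents that add atoms: acetone, CC(C)=O
Why: Kabbe condensation: pyrrolidine-mediated aldol condensation of the acetyl group with acetone gives enone 3, whose ortho phenol closes ring D by 6-endo-trig oxa-Michael addition.

**Step 3**
Reactants: 4 6-bromo-8-methoxy-2,2-dimethylchroman-4-one
Product: 5 6-bromo-8-hydroxy-2,2-dimethylchroman-4-one
Conditions: BBr3, CH2Cl2, −78 to 0 °C; aqueous work-up
Reagents that add atoms: none
Why: Boron tribromide ether cleavage: bromide removes the methyl group of the boron-bound aryl methyl ether by SN2, the only ether carbon open to such attack, while ketone and aryl bromide are inert.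

**Step 4**
Reactants: 5 6-bromo-8-hydroxy-2,2-dimethylchroman-4-one
Product: 6 8-(benzyloxy)-6-bromo-2,2-dimethylchroman-4-one
Conditions: BnBr, K2CO3, DMF, rt
Reagents that add atoms: benzyl bromide, BrCc1ccccc1
Why: Williamson ether synthesis on the only free phenol; the benzyl group should survive steps 5 to 7 and leave in step 8 together with the two ring-A benzyl groups.

**Step 5**
Reactants: 6 8-(benzyloxy)-6-bromo-2,2-dimethylchroman-4-one
Product: 7 8-(benzyloxy)-2,2-dimethyl-4-oxochroman-6-carbaldehyde
Conditions: Pd(OAc)2, n-BuPAd2, TMEDA, CO/H2 (1:1, 5 bar), toluene, 100 °C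
Reagents that add atoms: carbon monoxide, [C-]#[O+]
Why: Palladium-catalysed reductive carbonylation (formylation) of the aryl bromide by oxidative addition, CO insertion and hydrogenolysis of the acyl-palladium species; ketone and benzyl ether should be inert to the homogeneous catalyst.

**Step 6**
Reactants: 7 8-(benzyloxy)-2,2-dimethyl-4-oxochroman-6-carbaldehyde
Product: 8 8-(benzyloxy)-2,2-dimethyl-6-[(2R)-4-oxooxetan-2-yl]chroman-4-one
Conditions: AcCl (slow addition), i-Pr2NEt, O-trimethylsilylquinine (10 mol%), LiClO4, CH2Cl2/Et2O, −78 °C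
Reagents that add atoms: acetyl chloride, CC(=O)Cl
Why: Catalytic asymmetric ketene–aldehyde [2+2] cycloaddition (acyl halide–aldehyde cyclocondensation): ketene made in the flask becomes a chiral ammonium enolate that adds to the Re face of the lithium-activated aldehyde and closes the oxetanone by 4-exo-trig acyl substitution, so the catalyst sets the new stereocentre as R while the conjugated ring-D ketone stays untouched.

**Step 7**
Reactants: 8 8-(benzyloxy)-2,2-dimethyl-6-[(2R)-4-oxooxetan-2-yl]chroman-4-one; 9 3,5-bis(benzyloxy)phenol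
Product: 13 (2S)-5,7-bis(benzyloxy)-2-[8-(benzyloxy)-2,2-dimethyl-4-oxochroman-6-yl]chroman-4-one, via potassium aryloxide 10 (not isolated), via potassium carboxylate 11 (not isolated), via mixed anhydride 12 (not isolated)
Conditions: 9, KHMDS, 18-crown-6, THF, 0 °C; then 8, 0 to 40 °C; solvent switch to CH2Cl2, TFAA, TFA (cat.), 0 °C to rt
Reagents that add atoms: none
Why: Aryloxide 10, freed from ion pairing by 18-crown-6, attacks the benzylic ring carbon of β-lactone 8 from the side opposite the ring oxygen (SN2, alkyl–oxygen cleavage with carboxylate as leaving group) to give 11, which TFAA turns into mixed anhydride 12; the ring carbon ortho to the new ether oxygen then attacks the activated acyl carbon and loses a proton, which forms the aryl ketone bond C4–C4a and closes ring C. The closest known reaction types are the aryloxide ring opening of β-propiolactone and β-butyrolactone to 3-aryloxyalkanoic acids and the TFAA-mediated intramolecular Friedel–Crafts acylation of 3-(3,5-dialkoxyphenoxy)propanoic acids to 5,7-dialkoxychroman-4-ones. Ring C closes by 6-exo-trig attack of the arene on the acyl carbon (intramolecular Friedel–Crafts acylation); the oxetanone is opened and no other ring is formed. The only stereocentre, C2, is set by stereospecific inversion of the R lactone carbon to S (substrate control) and should not be touched afterwards, because the ring closure runs under acidic conditions in which the base-driven chalcone–flavanone equilibrium that racemizes C2 does not operate. The step needs O-alkylation at the lactone alkyl carbon instead of acyl attack, C-alkylation, elimination or ionization, and three features should secure this: acyl attack is reversible because re-closure of the lactone expels aryloxide whereas carboxylate departure is not, the C3–H bonds of the four-membered ring cannot align with the C4–O bond (lactone numbering) so that elimination to the cinnamate is stereoelectronically disfavoured, and the para oxygen of ring B is a vinylogous ester oxygen next to a meta acyl group, which disfavours SN1 ionization. Regiochemistry of the acylation is no issue, since the two CH positions ortho to the ether oxygen are equivalent and the third CH, between the two benzyloxy groups, cannot be reached through a six-membered transition state.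

**Step 8**
Reactants: 13 (2S)-5,7-bis(benzyloxy)-2-[8-(benzyloxy)-2,2-dimethyl-4-oxochroman-6-yl]chroman-4-one
Product: 14 (2S)-5,7-dihydroxy-2-(8-hydroxy-2,2-dimethyl-4-oxochroman-6-yl)chroman-4-one
Conditions: H2 (1 atm), 10% Pd/C, EtOAc/MeOH, rt
Reagents that add atoms: none
Why: Catalytic hydrogenolysis of the three aryl benzyl ethers under neutral conditions, which should leave the base-labile C2 stereocentre and both electron-rich aryl ketones untouched.

**Compound list**
1 | 1-(2-hydroxy-3-methoxyphenyl)ethan-1-one | CC(=O)c1cccc(OC)c1O | starting material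
2 | 1-(5-bromo-2-hydroxy-3-methoxyphenyl)ethan-1-one | CC(=O)c1cc(Br)cc(OC)c1O | intermediate
3 | 1-(5-bromo-2-hydroxy-3-methoxyphenyl)-3-methylbut-2-en-1-one (not isolated) | CC(C)=CC(=O)c1cc(Br)cc(OC)c1O | intermediate
4 | 6-bromo-8-methoxy-2,2-dimethylchroman-4-one | CC1(C)CC(=O)c2cc(Br)cc(OC)c2O1 | intermediate
5 | 6-bromo-8-hydroxy-2,2-dimethylchroman-4-one | CC1(C)CC(=O)c2cc(Br)cc(O)c2O1 | intermediate
6 | 8-(benzyloxy)-6-bromo-2,2-dimethylchroman-4-one | CC1(C)CC(=O)c2cc(Br)cc(OCc3ccccc3)c2O1 | intermediate
7 | 8-(benzyloxy)-2,2-dimethyl-4-oxochroman-6-carbaldehyde | CC1(C)CC(=O)c2cc(C=O)cc(OCc3ccccc3)c2O1 | intermediate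
8 | 8-(benzyloxy)-2,2-dimethyl-6-[(2R)-4-oxooxetan-2-yl]chroman-4-one | CC1(C)CC(=O)c2cc([C@H]3CC(=O)O3)cc(OCc4ccccc4)c2O1 | intermediate
9 | 3,5-bis(benzyloxy)phenol | Oc1cc(OCc2ccccc2)cc(OCc3ccccc3)c1 | starting material
10 | potassium 3,5-bis(benzyloxy)phenoxide (not isolated) | [K+].[O-]c1cc(OCc2ccccc2)cc(OCc3ccccc3)c1 | intermediate
11 | potassium (3S)-3-[3,5-bis(benzyloxy)phenoxy]-3-[8-(benzyloxy)-2,2-dimethyl-4-oxochroman-6-yl]propanoate (not isolated) | [K+].CC1(C)CC(=O)c2cc([C@H](CC(=O)[O-])Oc3cc(OCc4ccccc4)cc(OCc5ccccc5)c3)cc(OCc6ccccc6)c2O1 | intermediate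
12 | (3S)-3-[3,5-bis(benzyloxy)phenoxy]-3-[8-(benzyloxy)-2,2-dimethyl-4-oxochroman-6-yl]propanoic trifluoroacetic anhydride (not isolated) | CC1(C)CC(=O)c2cc([C@H](CC(=O)OC(=O)C(F)(F)F)Oc3cc(OCc4ccccc4)cc(OCc5ccccc5)c3)cc(OCc6ccccc6)c2O1 | intermediate
13 | (2S)-5,7-bis(benzyloxy)-2-[8-(benzyloxy)-2,2-dimethyl-4-oxochroman-6-yl]chroman-4-one | CC1(C)CC(=O)c2cc([C@@H]3CC(=O)c4c(OCc5ccccc5)cc(OCc6ccccc6)cc4O3)cc(OCc7ccccc7)c2O1 | intermediate
14 | (2S)-5,7-dihydroxy-2-(8-hydroxy-2,2-dimethyl-4-oxochroman-6-yl)chroman-4-one | CC1(C)CC(=O)c2cc([C@@H]3CC(=O)c4c(O)cc(O)cc4O3)cc(O)c2O1 | target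

**Step count and risks**
Total step count: 8. Longest linear sequence: 8 steps (1 to 14); phenol 9 enters in step 7.

Steps most likely to fail:

1. Step 7. In the first stage the aryloxide may attack the lactone carbonyl and the resulting aldolate may fragment by retro-aldol cleavage. The carboxylate formed may also open further lactone (oligomerization), or the substitution may drift towards an ionizing pathway with loss of configuration. The fallback sets out from 8 and comes back to the route at 13 through 12. Base-catalysed methanolysis of 8 (MeOH, cat. K2CO3, 0 °C; acyl–oxygen cleavage, carbinol carbon untouched) should give methyl (3R)-3-[8-(benzyloxy)-2,2-dimethyl-4-oxochroman-6-yl]-3-hydroxypropanoate F1. Mitsunobu etherification of F1 with 9 (PPh3, DIAD, toluene, 0 °C) should give, with inversion, methyl (3S)-3-[3,5-bis(benzyloxy)phenoxy]-3-[8-(benzyloxy)-2,2-dimethyl-4-oxochroman-6-yl]propanoate F2. Saponification (LiOH, THF/H2O, 0 °C) should give (3S)-3-[3,5-bis(benzyloxy)phenoxy]-3-[8-(benzyloxy)-2,2-dimethyl-4-oxochroman-6-yl]propanoic acid F3, which TFAA in CH2Cl2 converts into mixed anhydride 12 and hence 13.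

2. Step 6. The cycloaddition may stall on a moderately electrophilic aryl aldehyde, facial discrimination may be insufficient, or the aryl lactone may decarboxylate on work-up. The fallback sets out from 7 and comes back at 8. An enantioselective Mukaiyama aldol addition of the tert-butyldimethylsilyl ketene acetal of ethyl acetate (SiCl4, chiral bisphosphoramide Lewis-base catalyst chosen for Re-face addition, CH2Cl2, −78 °C) should give ethyl (3R)-3-[8-(benzyloxy)-2,2-dimethyl-4-oxochroman-6-yl]-3-hydroxypropanoate F4. Saponification (LiOH, THF/H2O) should give (3R)-3-[8-(benzyloxy)-2,2-dimethyl-4-oxochroman-6-yl]-3-hydroxypropanoic acid F5. Benzenesulfonyl chloride in pyridine at 0 °C activates the carboxyl group as (3R)-3-[8-(benzyloxy)-2,2-dimethyl-4-oxochroman-6-yl]-3-hydroxypropanoic benzenesulfonic anhydride F6, which should lactonize with retention at the carbinol carbon to 8.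

3. Step 8. Hydrogenolysis may not stop at the benzyl ethers: the cyclic benzylic C2–O1 bond may be cleaved with opening of ring C, or an aryl ketone may be reduced. The fallback sets out from 13 and comes back at 14. It is a Lewis-acid debenzylation with BCl3 and pentamethylbenzene as cation scavenger in CH2Cl2 at −78 °C, which involves neither reduction nor base and makes no new compound on the way.

**Further compounds**
F1 | step 7 | methyl (3R)-3-[8-(benzyloxy)-2,2-dimethyl-4-oxochroman-6-yl]-3-hydroxypropanoate | CC1(C)CC(=O)c2cc([C@@H](CC(=O)OC)O)cc(OCc3ccccc3)c2O1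
F2 | step 7 | methyl (3S)-3-[3,5-bis(benzyloxy)phenoxy]-3-[8-(benzyloxy)-2,2-dimethyl-4-oxochroman-6-yl]propanoate | CC1(C)CC(=O)c2cc([C@H](CC(=O)OC)Oc3cc(OCc4ccccc4)cc(OCc5ccccc5)c3)cc(OCc6ccccc6)c2O1
F3 | step 7 | (3S)-3-[3,5-bis(benzyloxy)phenoxy]-3-[8-(benzyloxy)-2,2-dimethyl-4-oxochroman-6-yl]propanoic acid | CC1(C)CC(=O)c2cc([C@H](CC(=O)O)Oc3cc(OCc4ccccc4)cc(OCc5ccccc5)c3)cc(OCc6ccccc6)c2O1
F4 | step 6 | ethyl (3R)-3-[8-(benzyloxy)-2,2-dimethyl-4-oxochroman-6-yl]-3-hydroxypropanoate | CC1(C)CC(=O)c2cc([C@@H](CC(=O)OCC)O)cc(OCc3ccccc3)c2O1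
F5 | step 6 | (3R)-3-[8-(benzyloxy)-2,2-dimethyl-4-oxochroman-6-yl]-3-hydroxypropanoic acid | CC1(C)CC(=O)c2cc([C@@H](CC(=O)O)O)cc(OCc3ccccc3)c2O1
F6 | step 6 | (3R)-3-[8-(benzyloxy)-2,2-dimethyl-4-oxochroman-6-yl]-3-hydroxypropanoic benzenesulfonic anhydride | CC1(C)CC(=O)c2cc([C@@H](CC(=O)OS(=O)(=O)c3ccccc3)O)cc(OCc4ccccc4)c2O1
F0 | step 8 | none | none
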